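(The numbers of this flask are invented; the result is computed.)

A ratio of two rates at one moment, self-condensation against entry into the target step, is followed here through two flasks that differ in one charge.

    reagent in the reaction phase + target → over-reacted product (k1 = 3.5 M⁻¹ s⁻¹)
    reagent in the reaction phase ⇌ reagent in the second phase, rate k2*([reagent in the reaction phase] - [reagent in the second phase]/K2) per volume of the first phase (K2 = 1.9, k2 = 0.062 s⁻¹)
    starting material + reagent in the reaction phase ⇌ target (K3 = 1000 M⁻¹, k3 = 11 M⁻¹ s⁻¹)
    2 starting material → self-condensation product (k4 = 13 M⁻¹ s⁻¹)
    starting material + target → side product (k5 = 9.4 M⁻¹ s⁻¹)

starting material 5.0 mM; reagent in the second phase 4.00 mM; time 2.5 min; volume of the second phase over the first 1.0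

1. target at 2.5 min, in percent of the starting material charged
2. the change that raises the amount of target at 2.5 min, in percent of the starting material charged most ("none" if none brings more than 2 percentage points) (south / west / none)
3. amount of target at 2.5 min, in percent of the starting material charged, after south

- south: doubling the transfer coefficient of step 2, all else as stated
- west: doubling the amount of reagent in the second phase, all else as stated

- percent here means starting material units held: one side product or self-condensation product counts as two
- two of one species on the left: rate k times its square, two consumed each time
- in the second phase: reagent in the second phase; everything else is in the first
- charges count per volume of the first phase; a concentration in a rate is the amount of a species over the volume of its own phase; every rate counts per litre of the first phase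
- run time (flask): 2.5 min

**First.** The reagent starts in the second phase. With partition ratio 1.9 and none consumed, c(reagent in the reaction phase) reaches 1.38 mM. It approaches this with a time constant of 10.6 s.

**Second.** Two starting material go at each turn of self-condensation. The diversion ratio D is therefore 2·k(self-condensation)·c(starting material) / [k(target step)·c(reagent in the reaction phase)], the rate at which starting material is lost to self-condensation over the rate at which it enters the target step. Its inverse is a selectivity factor. With the charge and the partition value, 8.57 is the value for the flask.

**Third.** D drifts down in step with c(starting material). With the reagent held at partition, integrating over the consumption of starting material gives the share entering the target step as ln(1+D)/D, here 26.4 %. Self-condensation takes the other 73.6 %.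

**Fourth.** The neighbour flask, charged with 1.2 mM, starts at 2.06. Since its D is lower than that of the flask, its reckoned entry share is larger, 54.3 %, and self-condensation takes 45.7 %.

**Fifth.** For the flask, this hand reckoning flatters the entry share, because the first half-life of starting material there, 7.69 s, is shorter than the reagent's time constant. It counts entries, not target standing at the asked time, so it gives no figure for the amount asked.

**Sixth.** The forecast gave 3.2 %, 3.6 % after south, and none as the best change, holding that “self-condensation consumes most of the starting material within seconds”.

**Seventh.** The flask gives 3.90 % of target, 4.06 % after south, and none as the best change, with west adding 0.76 percentage points. At 2.50 min, self-condensation product stands at 83.2 % in the flask and 58.4 % in the neighbour flask, with target at 3.90 % and 12.3 %. Read at 0.0927 min, D in the flask is 13, higher than the reckoned value. At 0.250 min, c(reagent in the reaction phase) in the flask is still 0.898 mM, and self-condensation product already holds 64.0 %.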